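Your winter and noon runs already say what to watch, and it shows when you compare them at 5.00 min. Describe the fall of [substrate] up to that time by an apparent constant, the ln of charge over what is left, divided by the time; this summarises that stretch and claims no order of reaction:

| setting | winter | noon | flask |
|---|---|---|---|
| substrate | 10 mM | 10 mM | 10 mM |
| reagent | 8 mM | 8 mM | 8.00 mM |
| free catalyst | 28 µM | 44 µM | 20 µM |
| impurity | 4.8 µM | 4.8 µM | 4.8 µM |
| remark | run made earlier | run made earlier |  |

- winter (time / min: target / %, substrate / %): 0.667: 4.5, 95.6; 2.00: 12.7, 87.4; 3.00: 19.1, 81.3; 5.00: 29.4, 70.6; 8.00: 42.1, 57.5; 10.0: 49.4, 50.3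
- noon (time / min: target / %, substrate / %): 0.667: 7.8, 92.6; 2.00: 20.5, 79.4; 3.00: 29.7, 70.3; 5.00: 43.8, 56.2; 8.00: 59.6, 39.7; 10.0: 66.6, 33.4

(standard deviation of a reading: 0.3 percentage points)

- on the list of suspects stand: reagent + free catalyst -> catalyst intermediate A; substrate + catalyst intermediate A -> catalyst intermediate B; catalyst intermediate B -> free catalyst + target; free catalyst + impurity -> spent catalyst

* factor on the rate of making target when 20% of the substrate are converted if free catalyst is charged twice over
* factor on the rate when 20% of the substrate are converted if free catalyst is charged at 100 µM instead

winter: 0.0696 /min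

noon: 0.115 /min

Noon's constant is 1.65 times winter's, more than the 1.57 by which its charge of free catalyst is larger, so part of the charge seems not to work. A line through both runs meets zero at:

3.58 µM

That is a reading, good to about 1 µM, and it lies near the impurity charge of 4.8 µM. So two amounts count: the free catalyst charged and the impurity charged. I take one catalyst lost per impurity. In the flask that leaves 15.2 µM of live catalyst, the free catalyst charged minus the impurity charged. With the rate proportional to it, my factors for the flask are:

twice the charge: 2.32

100 µM: 6.26

The forecast says 2.28 (2.15 to 2.4) and 6.1 (5.6 to 6.6), on the grounds that “a roughly stoichiometric poison is removing catalyst”. It takes 4.4 µM as lost, so its factors stand below mine.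

    reagent + free catalyst → catalyst intermediate A (k = 8000 /M/min)
    substrate + catalyst intermediate A → catalyst intermediate B (k = 9900 /M/min)
    catalyst intermediate B → free catalyst + target (k = 120 /min)
    free catalyst + impurity → spent catalyst (k = 72000 /M/s)

The flask gives 2.32 and 6.26, inside both forecast ranges; a first factor at the 2.00 of the one-step fit, first order in substrate and free catalyst, would have broken the forecast. By 1.20 min the flask holds impurity at 0% of its charge and spent catalyst at 24.0% of the catalyst charged. Live catalyst carries to the flask with twice the charge: 15.2 µM over 35.2 µM is 0.432, and that flask reaches 20% conversion in 0.433 of this flask's time.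

The runs were generated by integration for an exercise.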